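The numbers in the tables stem from a simulated flask from invented constants, noise included.

The pitfall in these flasks is to count partner by its charge, as if every equivalent were waiting for starting material.

| flask | starting material | partner | second substrate | third substrate | remark | time |
|---|---|---|---|---|---|---|
| elm | 0.10 M | 1.8 equiv | 0.092 equiv | 5 equiv | run made earlier |  |
| ash | 0.10 M | 1.8 equiv | 0.52 equiv | 5 equiv | run made earlier |  |
| birch | 0.10 M | 1.6 equiv | 0.20 equiv | 5 equiv | run made earlier |  |
| dawn | 0.10 M | 1.20 equiv | 0.400 equiv | 5.00 equiv |  | 6.0 min |
| autumn | 0.10 M | 1.80 equiv | 0.200 equiv | 5.00 equiv |  | 6.0 min |
| spring | 0.10 M | 1.80 equiv | 0.800 equiv | 10.0 equiv |  | 6.0 min |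
| midnight | 0.15 M | 1.80 equiv | 0.130 equiv | 7.50 equiv |  | 6.0 min |

- elm (time / min: target / %, starting material / %): 0.667: 31.9, 68.1; 1.33: 49.1, 51.0; 2.00: 58.9, 41.1; 3.00: 68.5, 32.5; 4.00: 73.5, 26.0
- ash (time / min: target / %, starting material / %): 0.250: 14.3, 86.0; 0.833: 34.0, 65.6; 1.33: 44.3, 55.5; 2.50: 57.5, 41.8; 3.00: 61.7, 38.1; 4.00: 66.8, 33.3
- birch (time / min: target / %, starting material / %): 0.833: 33.0, 67.3; 1.50: 45.7, 53.9; 2.50: 57.5, 42.2; 3.00: 60.9, 38.7; 4.00: 66.1, 34.1

(readings scatter by 0.3 percentage points)

- ranking by amount of target, in percent of the starting material charged, from high to low, at 6.0 min (dawn / autumn / spring / midnight)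
- the same order at 80 s (dawn / autumn / spring / midnight)
- the amount of target, in percent of the starting material charged of the flask you put first, at 6.0 min
- the amount of target, in percent of the starting material charged of the flask you put last, at 6.0 min

- what was read earlier has a scatter of 0.3 percentage points, one standard deviation

I counted partner as a budget, with every amount as a fraction of the starting material charged. Let a be the starting material left and b the partner left. Then the slope of ln a is k times b, and if partner also leaks away in proportion to third substrate, the leak so far is −ln a divided by S.

In elm, the first reading gave a slope of 0.576 /min. I replaced the partner curve by its mean, 1.59, which is the charge less half the target read and half the second substrate, so k came to 0.361 /min. Between the last two readings I took a as one minus target, since the two columns at 3.00 min sum to 101%. That slope, 0.173 /min, gave b = 0.478 at a mean target of 0.710. Charging the second substrate in full left a leak of 0.520, and so S = 2.38. This S, the selectivity factor, is the partner taken by target per partner leaked when a is whole, at 5 equiv of third substrate. The mean omitted the early leak, and putting it back moved k to 0.380 /min and S to 2.28, so I carried S with that width.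

The same reckoning on ash, with a mean target of 0.643 and b = 0.396, gave S = 4.25. The two ways parted, and I took ash as the one that cheated: its charge of 0.52 equiv was entered whole, while elm could err by 0.092 equiv at most. Holding S from elm, ash needed a second-substrate toll of 0.330, which is 63.5% of its charge.

For dawn, that share left a budget of 0.946. I assumed S falls inversely with the equivalents of third substrate and does not depend on concentration.

The forecast read autumn > midnight > spring > dawn at 6.0 min and midnight > autumn > spring > dawn at 80 s, with 79% at the top and 53.5% at the bottom, and it said “Partner then runs out, giving plateaus”. My budget gave no curve of its own. Held against the forecast's low value, it left 0.0896 of partner in dawn, and I accepted that value.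

The flasks gave autumn > midnight > spring > dawn and midnight > autumn > spring > dawn, with 77.8% and 54.3%.

    starting material + partner → target (k = 0.0651 /M/s)
    second substrate + partner → second product (k = 0.230 /M/s)
    third substrate + partner → third product (k = 0.00570 /M/s)
    2 second substrate → homo dimer (k = 0.337 /M/s)

In dawn, partner went to target 2.3 times as fast as to third product at the start, but 1.1 times as fast at 6.00 min, and S times the 45.7% of starting material then left is 1.09. In midnight, S scaled to its third substrate is 1.59, and at 6.00 min that flask's 24.3% of starting material with 0.874 of third product, as a fraction of the starting material charged, gives −ln a over third product of 1.62.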